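At early times the noon and dawn runs still show what was charged, so the useful question is how long that lasts.

all flasks: starting material 0.37 M

|  | other conformer | remark | time |
|---|---|---|---|
| noon | 0.052 M | run made earlier |  |
| dawn | 0.081 M | run made earlier |  |
| flask | 0.0370 M |  | 4.0 h |

| run | time / h | isomer of the product / % | target / % |
|---|---|---|---|
| noon | 0.200 | 12.0 | 8.4 |
| noon | 0.667 | 24.8 | 24.0 |
| noon | 1.00 | 30.2 | 30.6 |
| noon | 2.00 | 37.9 | 43.9 |
| noon | 2.50 | 39.5 | 48.0 |
| noon | 3.00 | 39.3 | 50.2 |
| dawn | 0.200 | 14.3 | 8.3 |
| dawn | 0.667 | 25.5 | 22.8 |
| dawn | 1.00 | 31.4 | 30.7 |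
| dawn | 2.00 | 38.4 | 43.8 |
| dawn | 2.50 | 39.5 | 47.1 |
| dawn | 3.00 | 39.3 | 49.7 |

(scatter of a reading: 0.3 percentage points)



1. share of isomer of the product in isomer of the product plus target at 20 s
2. share of isomer of the product in isomer of the product plus target at 4.0 h
3. which of isomer of the product and target there is more of at 4.0 h

Start with the main step by itself: as a working picture, let the charge feed target and isomer of the product side by side; the noon run between 0.667 h and 1.00 h then reads a share of isomer of 45.0%.

Now add the other conformer, as a fraction of the charge: 12.3% at noon, 18.0% at dawn, 9.09% in the flask. At 0.200 h the share of isomer reads 58.8% at noon and 63.3% at dawn, so I expect the flask at 20 s to stand above the main-step share, but these readings start too late to say by how much.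

At 3.00 h the same runs read 43.9% and 44.2%, a gap within the scatter of 0.3 percentage points. Divided by the difference in conformer fraction, that gap gives 0.0438: this change of the late share per unit of conformer fraction charged, with the starting material held at its charge, is the charge memory. It is a reading, no firmer than that gap.

Last comes the slow process: the noon share falls from 45.1% at 2.50 h to 43.9%. Correcting noon by the memory and running that drift on to 4.0 h, I reckon 41.3% for the flask, with target ahead.

The forecast gives 61% at 20 s, 42% at 4.0 h and target ahead, holding that “the conformer goes preferentially and fairly quickly to isomer”. Its late share lies slightly above mine.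

The flask gives 73.5% at 20 s and 41.8% at 4.0 h, with target at 53.8% and isomer of the product at 38.6%.

    other conformer → isomer of the product (k = 0.00407 s⁻¹)
    starting material → target (k = 1.38 × 10⁻⁴ s⁻¹)
    other conformer ⇌ dormant form (K = 85.6, k = 5.39 × 10⁻⁴ s⁻¹)
    target ⇌ isomer of the product (K = 0.570, k = 3.13 × 10⁻⁵ s⁻¹)
    starting material ⇌ other conformer (K = 0.0659, k = 2.75 × 10⁻⁴ s⁻¹)

In the flask at 0.620 h, the other conformer has a half-life of 2.8 min by its conversion into isomer of the product, while target has one of 6.2 h by the forward rate of its conversion into isomer of the product. My 41.3% stands beside the flask's 41.8%. The neighbour with 0.063 M of other conformer has a conformer fraction of 14.5%, so from the flask's late share the memory reckons 42.0% for it, and that neighbour stands at 42.2%.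

All runs are calculated with made-up constants; the scatter is artificial.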